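**Retrosynthetic overview**

1. The strategy rests on one feature found in both 1,4-dioxane rings: the aryl-bearing carbon C2 and the CH2OH-bearing carbon C3 are trans, C2 is bonded to the benzo oxygen meta to that ring's carbon side chain and C3 to the oxygen para to it. This is the imprint of an E-ArCH=CH–CH2OH alkene that gained the two oxygens of a 3,4-dihydroxyaryl unit on one face.
2. Each dioxane is cut first at O(para)–C3 (6-exo opening of a terminal oxirane by the phenoxide, inversion) and then at O(meta)–C2 (phenoxide opening of a Sharpless 2,3-epoxy alcohol at its benzylic carbon, inversion). The oxirane is made from the intervening 1,2-diol through its primary tosylate.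
3. The cinnamyl alcohol for the outer ring is the inner benzodioxane aldehyde homologated by HWE olefination and DIBAL-H reduction, so one phenol, 4-allyloxy-3-hydroxybenzaldehyde, serves twice. The propenol of the target is made the same way from the last aldehyde, with the acidic deprotection placed before the final ester reduction.
4. Ring order: inner dioxane (step 8, D-tartrate series), then outer dioxane (step 16, L-tartrate series); the three benzene rings are bought.

Key step: step 8

Remark: the p-alkoxyphenyl epoxy alcohols 4 and 16 are assumed to be too acid-labile for chromatography and are carried crude from a basic work-up; the benzylic C–O bonds then meet no Lewis or protic acid until step 18.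

Abbreviations used in names: MOM = CH2OCH3; TBS = Si(CH3)2C(CH3)3; ArM = 3,4-bis(methoxymethoxy)phenyl; BD = (2S,3S)-3-ArM-2-(TBSOCH2)-2,3-dihydro-1,4-benzodioxin-6-yl (the silylated inner benzodioxane, C2 = CH2O-bearing carbon, C3 = aryl-bearing carbon).

**Route**

Step 1
Reactants: 1 caffeic acid
Product: 2 methoxymethyl (E)-3-[3,4-bis(methoxymethoxy)phenyl]prop-2-enoate
Conditions: MOMCl (3.5 equiv), i-Pr2NEt (4.5 equiv), DMF, 0 °C to rt
Reagents that add atoms: chloromethyl methyl ether, COCCl
Why: Williamson-type O-alkylation with the reactive α-chloro ether should convert both phenols and the carboxylic acid, masking the catechol as base-stable MOM ethers and giving an ester ready for reduction.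

Step 2
Reactants: 2 methoxymethyl (E)-3-[3,4-bis(methoxymethoxy)phenyl]prop-2-enoate
Product: 3 (E)-3-[3,4-bis(methoxymethoxy)phenyl]prop-2-en-1-ol
Conditions: DIBAL-H (3 equiv), CH2Cl2, −78 to 0 °C; Rochelle salt work-up
Reagents that add atoms: none
Why: DIBAL-H reduction of an α,β-unsaturated ester is 1,2-selective and should give the E-allylic alcohol without touching the alkene or the aryl MOM ethers.

Step 3
Reactants: 3 (E)-3-[3,4-bis(methoxymethoxy)phenyl]prop-2-en-1-ol
Product: 4 [(2R,3R)-3-ArM-oxiran-2-yl]methanol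
Conditions: Ti(Oi-Pr)4 (10 mol%), D-(−)-DIPT (13 mol%), t-BuOOH (2 equiv, decane), 4 Å MS, CH2Cl2, −25 °C; aq. NaOH/brine work-up, used crude
Reagents that add atoms: tert-butyl hydroperoxide, CC(C)(C)OO
Why: Sharpless asymmetric epoxidation of an E-allylic alcohol, in which the D-(−)-tartrate titanium complex delivers oxygen to the alkene face that gives the (2R,3R)-epoxy alcohol (the mirror image of the (2S,3S) product formed from cinnamyl alcohols with L-(+)-tartrate), so both oxirane centres are set by the reagent.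

Step 4
Reactants: 5 3,4-dihydroxybenzaldehyde
Product: 6 4-(allyloxy)-3-hydroxybenzaldehyde
Conditions: allyl bromide (1.05 equiv), NaHCO3 (1.5 equiv), NaI (cat.), DMF, 40 °C
Reagents that add atoms: allyl bromide, C=CCBr
Why: Regioselective Williamson ether synthesis, since bicarbonate ionises only the 4-OH (para to the formyl group and far more acidic than the 3-OH), so allylation should go to O-4 and leave the 3-OH free as the nucleophile for steps 5 and 13.

Step 5
Reactants: 4 [(2R,3R)-3-ArM-oxiran-2-yl]methanol; 6 4-(allyloxy)-3-hydroxybenzaldehyde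
Product: 7 4-(allyloxy)-3-{[(1S,2R)-1-ArM-2,3-dihydroxypropyl]oxy}benzaldehyde
Conditions: 6 (2 equiv), Cs2CO3 (1 equiv), DMF, 60 °C
Reagents that add atoms: none
Why: Base-mediated SN2 opening of a 3-aryl-2,3-epoxy alcohol by a phenoxide at the benzylic carbon, run without any Lewis acid so that the electron-rich arene speeds a concerted displacement instead of ionisation; inversion makes the aryl ether carbon S while C2 keeps its R configuration, and any leakage would appear as a separable diastereomer, not as loss of enantiopurity.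

Step 6
Reactants: 7 4-(allyloxy)-3-{[(1S,2R)-1-ArM-2,3-dihydroxypropyl]oxy}benzaldehyde
Product: 9 4-(allyloxy)-3-{(S)-ArM[(2R)-oxiran-2-yl]methoxy}benzaldehyde, via primary tosylate 8 (not isolated)
Conditions: TsCl (1.05 equiv), Et3N, Bu2SnO (2 mol%), CH2Cl2, 0 °C to rt; then K2CO3, MeOH, rt
Reagents that add atoms: none
Why: Tin-catalysed sulfonylation is selective for the primary hydroxyl of a 1,2-diol, and the secondary alkoxide then closes the oxirane by a 3-exo-tet Williamson displacement that does not touch the C2–O bond, so the oxirane carbon stays R.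

Step 7
Reactants: 9 4-(allyloxy)-3-{(S)-ArM[(2R)-oxiran-2-yl]methoxy}benzaldehyde
Product: 10 4-hydroxy-3-{(S)-ArM[(2R)-oxiran-2-yl]methoxy}benzaldehyde
Conditions: Pd(PPh3)4 (5 mol%), N-methylaniline (3 equiv), THF, rt
Reagents that add atoms: none
Why: Tsuji–Trost-type deallylation, in which Pd(0) ionises the allyl aryl ether with the formyl-stabilised phenoxide as leaving group and N-methylaniline traps the π-allyl unit, this amine being too weak a base to ionise the phenol and too poor a nucleophile to open the oxirane at rt.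

Step 8
Reactants: 10 4-hydroxy-3-{(S)-ArM[(2R)-oxiran-2-yl]methoxy}benzaldehyde
Product: 11 (2S,3S)-3-ArM-2-(hydroxymethyl)-2,3-dihydro-1,4-benzodioxine-6-carbaldehyde
Conditions: K2CO3 (1.5 equiv), DMF (0.02 M), 60 °C
Reagents that add atoms: none
Why: Carbonate ionises the phenol para to the formyl group and this phenoxide attacks the internal oxirane carbon from the side opposite its C–O bond, an intramolecular SN2 epoxide opening of the kind that turns 2-(oxiranylmethoxy)phenols into 2-hydroxymethyl-1,4-benzodioxanes. The dioxane ring closes in the 6-exo-tet mode, the breaking C–O bond lying outside the new ring, and the alkoxide set free becomes the CH2OH group. The one new stereocentre, the CH2OH-bearing ring carbon, is fixed by inversion of the (R)-oxirane carbon to S; with the S aryl-bearing carbon made by inversion in step 5 this equals syn addition of the two phenol oxygens to the former E-alkene, so aryl and CH2OH should come out trans. The step needs attack at the internal carbon to outrun 7-endo attack at the oxirane CH2 and intermolecular opening; the shorter tether, the anti alignment reachable in a chair-like transition state with the aryl group equatorial, and dilution should secure this. Nothing else in 10 is electrophilic toward a phenoxide, and the MOM ethers, the aldehyde and the benzylic aryl ether are stable to carbonate.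

Step 9
Reactants: 11 (2S,3S)-3-ArM-2-(hydroxymethyl)-2,3-dihydro-1,4-benzodioxine-6-carbaldehyde
Product: 12 (2S,3S)-3-ArM-2-(TBSOCH2)-2,3-dihydro-1,4-benzodioxine-6-carbaldehyde
Conditions: TBSCl, imidazole, DMF, rt
Reagents that add atoms: tert-butyldimethylsilyl chloride, CC(C)(C)[Si](C)(C)Cl
Why: Standard imidazole-promoted silylation of the primary alcohol, so that this hydroxyl cannot compete in the primary tosylation of step 14.

Step 10
Reactants: 12 (2S,3S)-3-ArM-2-(TBSOCH2)-2,3-dihydro-1,4-benzodioxine-6-carbaldehyde; 13 trimethyl phosphonoacetate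
Product: 14 methyl (E)-3-BD-prop-2-enoate
Conditions: 13 (1.3 equiv), LiCl, DBU, MeCN, rt
Reagents that add atoms: none
Why: Horner–Wadsworth–Emmons olefination under Masamune–Roush conditions should give the E-cinnamate from the aromatic aldehyde and is mild enough for the silyl and MOM ethers.

Step 11
Reactants: 14 methyl (E)-3-BD-prop-2-enoate
Product: 15 (E)-3-BD-prop-2-en-1-ol
Conditions: DIBAL-H (2.5 equiv), CH2Cl2, −78 °C; Rochelle salt work-up
Reagents that add atoms: none
Why: 1,2-selective DIBAL-H reduction of the unsaturated ester, as in step 2, with the TBS and MOM ethers and the dioxane inert.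

Step 12
Reactants: 15 (E)-3-BD-prop-2-en-1-ol
Product: 16 [(2S,3S)-3-BD-oxiran-2-yl]methanol
Conditions: Ti(Oi-Pr)4 (20 mol%), L-(+)-DIPT (26 mol%), t-BuOOH (2 equiv, decane), 4 Å MS, CH2Cl2, −25 °C; aq. NaOH/brine work-up, used crude
Reagents that add atoms: tert-butyl hydroperoxide, CC(C)(C)OO
Why: Sharpless asymmetric epoxidation under reagent control, where L-(+)-tartrate should give the (2S,3S)-epoxy alcohol and the remote dioxane stereocentres exert no meaningful bias.

Step 13
Reactants: 16 [(2S,3S)-3-BD-oxiran-2-yl]methanol; 6 4-(allyloxy)-3-hydroxybenzaldehyde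
Product: 17 4-(allyloxy)-3-{[(1R,2S)-1-BD-2,3-dihydroxypropyl]oxy}benzaldehyde
Conditions: 6 (2 equiv), Cs2CO3 (1 equiv), DMF, 60 °C
Reagents that add atoms: none
Why: The same Lewis-acid-free SN2 opening at the benzylic oxirane carbon as in step 5, with inversion making the aryl ether carbon R and C2 staying S; the alkyl TBS ether is stable to carbonate in DMF.

Step 14
Reactants: 17 4-(allyloxy)-3-{[(1R,2S)-1-BD-2,3-dihydroxypropyl]oxy}benzaldehyde
Product: 19 4-(allyloxy)-3-{(R)-BD[(2S)-oxiran-2-yl]methoxy}benzaldehyde, via primary tosylate 18 (not isolated)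
Conditions: TsCl (1.05 equiv), Et3N, Bu2SnO (2 mol%), CH2Cl2, 0 °C to rt; then K2CO3, MeOH, rt
Reagents that add atoms: none
Why: Tin-catalysed primary-selective tosylation and 3-exo-tet Williamson closure as in step 6, leaving the C2–O bond intact so the oxirane carbon stays S.

Step 15
Reactants: 19 4-(allyloxy)-3-{(R)-BD[(2S)-oxiran-2-yl]methoxy}benzaldehyde
Product: 20 4-hydroxy-3-{(R)-BD[(2S)-oxiran-2-yl]methoxy}benzaldehyde
Conditions: Pd(PPh3)4 (5 mol%), N-methylaniline (3 equiv), THF, rt
Reagents that add atoms: none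
Why: Tsuji–Trost-type deallylation as in step 7, compatible with the oxirane, aldehyde, TBS and MOM groups.

Step 16
Reactants: 20 4-hydroxy-3-{(R)-BD[(2S)-oxiran-2-yl]methoxy}benzaldehyde
Product: 21 (2R,3R)-3-BD-2-(hydroxymethyl)-2,3-dihydro-1,4-benzodioxine-6-carbaldehyde
Conditions: K2CO3 (1.5 equiv), DMF (0.02 M), 60 °C
Reagents that add atoms: none
Why: The same 6-exo-tet phenoxide opening of the terminal oxirane as in step 8, here inverting the (S)-oxirane carbon to R and so closing the outer dioxane trans.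

Step 17
Reactants: 21 (2R,3R)-3-BD-2-(hydroxymethyl)-2,3-dihydro-1,4-benzodioxine-6-carbaldehyde; 13 trimethyl phosphonoacetate
Product: 22 methyl (E)-3-[(2R,3R)-3-BD-2-(hydroxymethyl)-2,3-dihydro-1,4-benzodioxin-6-yl]prop-2-enoate
Conditions: 13 (1.5 equiv), LiCl, DBU, MeCN, rt
Reagents that add atoms: none
Why: Horner–Wadsworth–Emmons olefination under Masamune–Roush conditions, whose amine base does not deprotonate the free primary alcohol, should give the E-cinnamate.

Step 18
Reactants: 22 methyl (E)-3-[(2R,3R)-3-BD-2-(hydroxymethyl)-2,3-dihydro-1,4-benzodioxin-6-yl]prop-2-enoate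
Product: 23 methyl (E)-3-[(2R,3R)-3-[(2S,3S)-3-(3,4-dihydroxyphenyl)-2-(hydroxymethyl)-2,3-dihydro-1,4-benzodioxin-6-yl]-2-(hydroxymethyl)-2,3-dihydro-1,4-benzodioxin-6-yl]prop-2-enoate
Conditions: HCl (1.25 M in MeOH), rt to 40 °C
Reagents that add atoms: none
Why: Acid-catalysed acetal exchange removes both aryl MOM ethers and methanolysis removes the primary TBS ether at the stage of the acid-inert methyl cinnamate, while both trans-dioxanes are the thermodynamically preferred isomers.

Step 19
Reactants: 23 methyl (E)-3-[(2R,3R)-3-[(2S,3S)-3-(3,4-dihydroxyphenyl)-2-(hydroxymethyl)-2,3-dihydro-1,4-benzodioxin-6-yl]-2-(hydroxymethyl)-2,3-dihydro-1,4-benzodioxin-6-yl]prop-2-enoate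
Product: 24 (E)-3-[(2R,3R)-3-[(2S,3S)-3-(3,4-dihydroxyphenyl)-2-(hydroxymethyl)-2,3-dihydro-1,4-benzodioxin-6-yl]-2-(hydroxymethyl)-2,3-dihydro-1,4-benzodioxin-6-yl]prop-2-en-1-ol
Conditions: DIBAL-H (8 equiv), THF, −78 to 0 °C; Rochelle salt work-up
Reagents that add atoms: none
Why: DIBAL-H reduction of a hydroxycinnamate ester carrying free phenols (the usual way from such esters to coniferyl-type alcohols), in which the four OH groups are first converted to aluminium alkoxides and the excess hydride reduces the ester 1,2, so the acid-sensitive p-alkoxycinnamyl alcohol is formed last and never meets acid.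

**Compound list**

1 | caffeic acid | O=C(O)/C=C/c1ccc(O)c(O)c1 | starting material
2 | methoxymethyl (E)-3-[3,4-bis(methoxymethoxy)phenyl]prop-2-enoate | COCOC(=O)/C=C/c1ccc(OCOC)c(OCOC)c1 | intermediate
3 | (E)-3-[3,4-bis(methoxymethoxy)phenyl]prop-2-en-1-ol | OC/C=C/c1ccc(OCOC)c(OCOC)c1 | intermediate
4 | [(2R,3R)-3-[3,4-bis(methoxymethoxy)phenyl]oxiran-2-yl]methanol | OC[C@H]1O[C@@H]1c1ccc(OCOC)c(OCOC)c1 | intermediate
5 | 3,4-dihydroxybenzaldehyde | O=Cc1ccc(O)c(O)c1 | starting material
6 | 4-(allyloxy)-3-hydroxybenzaldehyde | O=Cc1ccc(OCC=C)c(O)c1 | intermediate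
7 | 4-(allyloxy)-3-{[(1S,2R)-1-[3,4-bis(methoxymethoxy)phenyl]-2,3-dihydroxypropyl]oxy}benzaldehyde | O=Cc1ccc(OCC=C)c(c1)O[C@@H](c1ccc(OCOC)c(OCOC)c1)[C@H](O)CO | intermediate
8 | (2R,3S)-3-[2-(allyloxy)-5-formylphenoxy]-3-[3,4-bis(methoxymethoxy)phenyl]-2-hydroxypropyl 4-methylbenzenesulfonate | O=Cc1ccc(OCC=C)c(c1)O[C@@H](c1ccc(OCOC)c(OCOC)c1)[C@H](O)COS(=O)(=O)c1ccc(C)cc1 | intermediate
9 | 4-(allyloxy)-3-{(S)-[3,4-bis(methoxymethoxy)phenyl][(2R)-oxiran-2-yl]methoxy}benzaldehyde | O=Cc1ccc(OCC=C)c(c1)O[C@@H](c1ccc(OCOC)c(OCOC)c1)[C@H]1CO1 | intermediate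
10 | 4-hydroxy-3-{(S)-[3,4-bis(methoxymethoxy)phenyl][(2R)-oxiran-2-yl]methoxy}benzaldehyde | O=Cc1ccc(O)c(c1)O[C@@H](c1ccc(OCOC)c(OCOC)c1)[C@H]1CO1 | intermediate
11 | (2S,3S)-3-[3,4-bis(methoxymethoxy)phenyl]-2-(hydroxymethyl)-2,3-dihydro-1,4-benzodioxine-6-carbaldehyde | O=Cc1ccc2c(c1)O[C@@H](c1ccc(OCOC)c(OCOC)c1)[C@H](CO)O2 | intermediate
12 | (2S,3S)-3-[3,4-bis(methoxymethoxy)phenyl]-2-{[(tert-butyldimethylsilyl)oxy]methyl}-2,3-dihydro-1,4-benzodioxine-6-carbaldehyde | O=Cc1ccc2c(c1)O[C@@H](c1ccc(OCOC)c(OCOC)c1)[C@H](CO[Si](C)(C)C(C)(C)C)O2 | intermediate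
13 | trimethyl phosphonoacetate | COC(=O)CP(=O)(OC)OC | starting material
14 | methyl (E)-3-[(2S,3S)-3-[3,4-bis(methoxymethoxy)phenyl]-2-{[(tert-butyldimethylsilyl)oxy]methyl}-2,3-dihydro-1,4-benzodioxin-6-yl]prop-2-enoate | COC(=O)/C=C/c1ccc2c(c1)O[C@@H](c1ccc(OCOC)c(OCOC)c1)[C@H](CO[Si](C)(C)C(C)(C)C)O2 | intermediate
15 | (E)-3-[(2S,3S)-3-[3,4-bis(methoxymethoxy)phenyl]-2-{[(tert-butyldimethylsilyl)oxy]methyl}-2,3-dihydro-1,4-benzodioxin-6-yl]prop-2-en-1-ol | OC/C=C/c1ccc2c(c1)O[C@@H](c1ccc(OCOC)c(OCOC)c1)[C@H](CO[Si](C)(C)C(C)(C)C)O2 | intermediate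
16 | [(2S,3S)-3-BD-oxiran-2-yl]methanol | OC[C@@H]1O[C@H]1c1ccc2c(c1)O[C@@H](c1ccc(OCOC)c(OCOC)c1)[C@H](CO[Si](C)(C)C(C)(C)C)O2 | intermediate
17 | 4-(allyloxy)-3-{[(1R,2S)-1-BD-2,3-dihydroxypropyl]oxy}benzaldehyde | O=Cc1ccc(OCC=C)c(c1)O[C@H](c1ccc2c(c1)O[C@@H](c1ccc(OCOC)c(OCOC)c1)[C@H](CO[Si](C)(C)C(C)(C)C)O2)[C@@H](O)CO | intermediate
18 | (2S,3R)-3-[2-(allyloxy)-5-formylphenoxy]-3-BD-2-hydroxypropyl 4-methylbenzenesulfonate | O=Cc1ccc(OCC=C)c(c1)O[C@H](c1ccc2c(c1)O[C@@H](c1ccc(OCOC)c(OCOC)c1)[C@H](CO[Si](C)(C)C(C)(C)C)O2)[C@@H](O)COS(=O)(=O)c1ccc(C)cc1 | intermediate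
19 | 4-(allyloxy)-3-{(R)-BD[(2S)-oxiran-2-yl]methoxy}benzaldehyde | O=Cc1ccc(OCC=C)c(c1)O[C@H](c1ccc2c(c1)O[C@@H](c1ccc(OCOC)c(OCOC)c1)[C@H](CO[Si](C)(C)C(C)(C)C)O2)[C@@H]1CO1 | intermediate
20 | 4-hydroxy-3-{(R)-BD[(2S)-oxiran-2-yl]methoxy}benzaldehyde | O=Cc1ccc(O)c(c1)O[C@H](c1ccc2c(c1)O[C@@H](c1ccc(OCOC)c(OCOC)c1)[C@H](CO[Si](C)(C)C(C)(C)C)O2)[C@@H]1CO1 | intermediate
21 | (2R,3R)-3-BD-2-(hydroxymethyl)-2,3-dihydro-1,4-benzodioxine-6-carbaldehyde | O=Cc1ccc2c(c1)O[C@H](c1ccc3c(c1)O[C@@H](c1ccc(OCOC)c(OCOC)c1)[C@H](CO[Si](C)(C)C(C)(C)C)O3)[C@@H](CO)O2 | intermediate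
22 | methyl (E)-3-[(2R,3R)-3-BD-2-(hydroxymethyl)-2,3-dihydro-1,4-benzodioxin-6-yl]prop-2-enoate | COC(=O)/C=C/c1ccc2c(c1)O[C@H](c1ccc3c(c1)O[C@@H](c1ccc(OCOC)c(OCOC)c1)[C@H](CO[Si](C)(C)C(C)(C)C)O3)[C@@H](CO)O2 | intermediate
23 | methyl (E)-3-[(2R,3R)-3-[(2S,3S)-3-(3,4-dihydroxyphenyl)-2-(hydroxymethyl)-2,3-dihydro-1,4-benzodioxin-6-yl]-2-(hydroxymethyl)-2,3-dihydro-1,4-benzodioxin-6-yl]prop-2-enoate | COC(=O)/C=C/c1ccc2c(c1)O[C@H](c1ccc3c(c1)O[C@@H](c1ccc(O)c(O)c1)[C@H](CO)O3)[C@@H](CO)O2 | intermediate
24 | (E)-3-[(2R,3R)-3-[(2S,3S)-3-(3,4-dihydroxyphenyl)-2-(hydroxymethyl)-2,3-dihydro-1,4-benzodioxin-6-yl]-2-(hydroxymethyl)-2,3-dihydro-1,4-benzodioxin-6-yl]prop-2-en-1-ol (CNP0234042.2) | OC/C=C/c1ccc2c(c1)O[C@H](c1ccc3c(c1)O[C@@H](c1ccc(O)c(O)c1)[C@H](CO)O3)[C@@H](CO)O2 | target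

**Step count and risks**

Total step count: 19. Longest linear sequence: 18 steps (steps 1–3 and 5–19, from caffeic acid); step 4 is a one-step branch whose product 6 enters at steps 5 and 13.

The three steps most likely to fail:

1. Step 3 (and its twin, step 12). The titanium alkoxide is a Lewis acid, and it, together with isopropanol, tartrate or hydroperoxide, may open the newly formed p-alkoxybenzylic oxirane at its benzylic carbon during the reaction and work-up, draining the product. Fallback: a Shi epoxidation of 3 (D-fructose-derived ketone catalyst, Oxone, K2CO3 buffer at about pH 10.5, MeCN/dimethoxymethane/water, 0 °C). This is dioxirane oxygen transfer in a basic medium free of Lewis acid, known for E-allylic alcohols of the cinnamyl type, and this catalyst enantiomer gives the (R,R) series. The fallback sets out from 3 and comes back to the route at 4 and makes no compound outside the list (F0: no new compound); the enantiomeric ketone would serve in the same way for 15 to 16.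

2. Step 8 (and its twin, step 16). Attack of the phenoxide at the unhindered oxirane CH2 (7-endo) or intermolecular opening may compete, because the internal carbon is flanked by the aryl-bearing carbon. Fallback: replace the epoxide opening by an intramolecular Mitsunobu etherification. It sets out from diol 7: selective silylation of the primary hydroxyl (TBSCl, imidazole, CH2Cl2, 0 °C) should give the primary TBS ether F1; deallylation (Pd(PPh3)4, N-methylaniline, THF, rt) should free the phenol F2; PPh3/DIAD in THF (0 °C to rt) should then close the dioxane by SN2 displacement of the activated secondary hydroxyl with inversion (R to S). With the primary oxygen blocked only the six-membered ring can form. The product is 12, where the fallback comes back to the route.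

3. Step 19. The polyaluminium phenoxide/alkoxide formed from the four free OH groups may precipitate or chelate, stalling the ester reduction and making release of the polar product from aluminium salts difficult. Fallback: protect, reduce, then deprotect with fluoride. It sets out from 23: persilylation (TBSCl, imidazole, DMF) should give the tetrakis-TBS ester F3; DIBAL-H (CH2Cl2, −78 °C) should give the tetrakis-TBS allylic alcohol F4; TBAF buffered with AcOH (THF, 0 °C) should remove all four silyl groups under conditions that neither ionise the cinnamyl alcohol nor leave a free phenoxide long enough to open the p-hydroxybenzylic ether. The product is 24, where the fallback comes back to the route.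

**Further compounds**

F0 | step 3 | none | none
F1 | step 8 | 4-(allyloxy)-3-{[(1S,2R)-1-[3,4-bis(methoxymethoxy)phenyl]-3-[(tert-butyldimethylsilyl)oxy]-2-hydroxypropyl]oxy}benzaldehyde | O=Cc1ccc(OCC=C)c(c1)O[C@@H](c1ccc(OCOC)c(OCOC)c1)[C@H](O)CO[Si](C)(C)C(C)(C)C
F2 | step 8 | 4-hydroxy-3-{[(1S,2R)-1-[3,4-bis(methoxymethoxy)phenyl]-3-[(tert-butyldimethylsilyl)oxy]-2-hydroxypropyl]oxy}benzaldehyde | O=Cc1ccc(O)c(c1)O[C@@H](c1ccc(OCOC)c(OCOC)c1)[C@H](O)CO[Si](C)(C)C(C)(C)C
F3 | step 19 | tetrakis-TBS ether of 23 (both phenols and both CH2OH groups silylated) | COC(=O)/C=C/c1ccc2c(c1)O[C@H](c1ccc3c(c1)O[C@@H](c1ccc(O[Si](C)(C)C(C)(C)C)c(O[Si](C)(C)C(C)(C)C)c1)[C@H](CO[Si](C)(C)C(C)(C)C)O3)[C@@H](CO[Si](C)(C)C(C)(C)C)O2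
F4 | step 19 | tetrakis-TBS ether of 24 (both phenols and both ring CH2OH groups silylated; allylic OH free) | OC/C=C/c1ccc2c(c1)O[C@H](c1ccc3c(c1)O[C@@H](c1ccc(O[Si](C)(C)C(C)(C)C)c(O[Si](C)(C)C(C)(C)C)c1)[C@H](CO[Si](C)(C)C(C)(C)C)O3)[C@@H](CO[Si](C)(C)C(C)(C)C)O2
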